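The target in Tuesday's flask reads 56 % at 0.417 h and 31 % at 1.33 h, then hardly moves. You want to know what this flask holds at 8.0 h and what to do with it then.

common to all: gas phase 21 mM (held); temperature 70 °C
- Tuesday's: starting material 0.11 M; the very flask that is asked about, followed so far
- Saturday's: starting material 0.22 M; run made earlier
- flask: starting material 0.11 M; time 8.0 h

- Tuesday's (time / h: target / %): 0.417: 56; 1.33: 31; 2.00: 31; 3.00: 29; 5.00: 26
- Saturday's (time / min: target / %): 8.00: 64; 25.0: 58; 40.0: 42; 60.0: 33; 90.0: 30

(readings scatter by 1.5 percentage points)

- noon: change nothing and wait 15 h more
- autumn: at 8.0 h raise the temperature by 25 K, then wait 15 h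
- midnight: at 8.0 h add starting material, 50.0 % of the amount charged, then wait 15 h
- dawn: at 8.0 h take out 90 % of the target then present, then wait 15 h

- target that was removed still counts
- what was read earlier has a scatter of 1.5 percentage points, one standard deviation
- at the start none of the gas phase is in solution
- the earlier runs do not show what temperature does; that part of a forecast is a guess
- additions bring no volume worth counting

1. target, in percent of the starting material first charged, at 8.0 h
2. the option that brings most further target ("none" if no option brings more than 2 percentage points) (noon / autumn / midnight / dawn / none)
3. target present, with what was taken out counted in, in percent of the starting material first charged, after autumn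
4. target present, with what was taken out counted in, in percent of the starting material first charged, after dawn

Start with the balance of the smaller charge, the gas. In Tuesday's flask the early reading means 61.6 mM of target, more than the 21 mM of gas held. Gas is therefore fed in as it is used, and the starting material is the limiting reagent.

Now the puzzle. At the pace of its first fall, 0.648 h⁻¹, Tuesday's target should read 2.88 % at 5.00 h, yet it reads 26 %. A loss that stops is a balance between the target and an unseen form. Saturday's flask, with twice the charge, ends at 30 %, so the balance is a ratio, not an amount.

The late readings of both flasks average 29.4 %. I take the low last reading as scatter and define ρ, the unseen form per unit of target at rest, as 2.40. The target's share of any pool is then one part in one plus ρ.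

My reckoning gives 29.4 % at 8.0 h, and noon adds nothing. The fall's half-life, 1.07 h, is shorter than the 15 h of waiting, so I expect ρ to return after noon, midnight and dawn, which stay at 70 °C. Midnight gains 15 percentage points. Dawn banks 26.5 %, and the rest of the pool refills to a total of 48.1 %, a gain of 19 points. Autumn changes ρ by an amount no run shows, so I pick dawn and leave autumn unranked.

The forecast gave 22.5 %, dawn as best, 3 % after autumn and 27 % after dawn, on the ground: “The pool then drains slowly”.

The flask gives 28.6 % at 8.0 h. The best option is autumn, gaining 30 points, against 14 points for midnight and 18 points for dawn. Autumn ends at 58.5 % and dawn at 46.9 %.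

    gas phase ⇌ dissolved gas, rate k1*(csat - [dissolved gas]) (kL = 5.40 min⁻¹)
    starting material + dissolved gas → target (k = 10.0 M⁻¹ min⁻¹, Ea = 67.0 kJ mol⁻¹)
    target ⇌ isomer of the product (K = 2.50, k = 0.0350 min⁻¹, Ea = 107 kJ mol⁻¹, ΔH = −53.0 kJ mol⁻¹)
    dissolved gas → decomposed reagent (k = 0.00230 min⁻¹, Ea = 100 kJ mol⁻¹)
    (constants at 70 °C)

The unseen form is the isomer of the product. After autumn's rise of 25 K, this flask ends with target at 58.5 %, which puts ρ at 0.708, against 2.50 in this flask at 8.0 h before the rise and the 2.40 I read off the runs. Carry that value to the neighbouring flask, kept at 95 °C from the start, the temperature autumn reaches, with amounts and time unchanged. One part in one plus ρ gives 58.5 % target. At 8.00 h that neighbouring flask holds 41.5 % isomer of the product and 58.5 % target.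

(All runs stem from a simulated flask with constants of no real substance, and the scatter is random.)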